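1. If each target takes one substrate and one partner, [substrate] − [partner] stays at its charged value, 27.9 mM. Partner is the limiting reagent, charged at 70.0 % of the substrate.

| flask | substrate | partner | free catalyst | remark | time |
|---|---|---|---|---|---|
| birch | 0.093 M | 0.0651 M | 0.93 mM | the very flask that is asked about, followed so far |  |
| alder | 0.093 M | 0.0651 M | 1.4 mM | run made earlier |  |
| flask | 0.093 M | 0.0651 M | 0.93 mM |  | 2.5 d |

birch run (percent of the substrate charged)

| time / h | target / % |
|---|---|
| 5.00 | 46 |
| 12.0 | 55 |
| 25.0 | 57 |
| 60.0 | 57 |

alder run (percent of the substrate charged)

| time / min | target / % |
|---|---|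
| 6.00 | 1 |
| 12.0 | 7 |
| 30.0 | 12 |
| 80.0 | 27 |

(readings scatter by 2 percentage points)

- south-west: at 2.5 d add partner, 100 % of the amount charged, then wait 30 h
- south: at 2.5 d take out 90 % of the released group then present, then wait 30 h
- north: at 2.5 d add free catalyst, 50.0 % of the amount charged, then wait 30 h
- west: change nothing and wait 30 h more

- additions leave the volume as it is
- the earlier runs were read with a standard deviation of 2 percentage points

* target, in percent of the substrate first charged, at 2.5 d
* the option that brings most further target ("none" if no option brings more than 2 percentage points) (south-west / south / north / west / none)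
* target present, in percent of the substrate first charged, after south-west
* target present, in percent of the substrate first charged, after north

2. My assumption is that target forms at rate k[free catalyst][substrate][partner] and free catalyst dies at rate kd[free catalyst]. Divide one rate by the other and time drops out. With the invariant, the integral closes: k[free catalyst]charged[substrate]charged/kd equals [substrate]charged/([substrate]charged − [partner]charged), times the ln of [substrate]/[partner] at the end over that ratio at the charge.

3. Birch's plateau of 57 % gives, as a reading, 2.80: this is the lifetime number, the work one charge of catalyst can do before it dies.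

4. Is one number enough? The share of it used by each reading gives kd: 0.156 h⁻¹ from 5.00 h and 0.179 h⁻¹ from 12.0 h, which roughly agree. Scaled to alder, it gives 33.0 % at 80.0 min, more than the 27 % read. So I use the number for the end of a run, not for its course.

5. My reckoning: birch stands at 57 % at 2.5 d, with 0.00873 % of its catalyst working, so I expect nothing from south-west, south or west. North multiplies the number to 4.20, which reads as 62.6 %, a gain of 5.6 points.

6. The forecast differs: 57 % now, best south-west, 81 % after south-west, 57 % after north, on the ground “So the flask is at equilibrium”.

7. The flask gives 56.9 %, best north, 56.9 % after south-west, 63.1 % after north.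

    free catalyst → spent catalyst (k = 0.00750 min⁻¹)
    substrate + free catalyst ⇌ catalyst intermediate A (K = 14.0 L mol⁻¹, k = 34.0 L mol⁻¹ min⁻¹)
    partner + catalyst intermediate A ⇌ catalyst intermediate B (K = 48.0 L mol⁻¹, k = 290 L mol⁻¹ min⁻¹)
    catalyst intermediate B → released group + catalyst intermediate C (k = 0.490 min⁻¹)
    catalyst intermediate C → free catalyst + target (k = 44.0 min⁻¹)

8. North stands at 63.1 % against the 62.6 % from the lifetime number. For a neighbour flask charged with 0.16 M of substrate, the number scales to 4.81 and reads 39.3 %; that flask gives 39.6 %. Birch has come to rest at 60.0 h, with spent catalyst at >99.9 %, while 43 % of the substrate and 19 % of the partner stand unbound. Ten times the time, at 600 h, birch still holds 56.9 % of target.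

The data were computed from invented constants.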